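**Retrosynthetic overview**
1. The seven-membered dioxepinone ring is closed late by lactonisation of a 2-aryloxybenzoic acid onto O6 of ring B (the isochromanone ring); two benzyl ethers (O6, O8) and one dioxolane (side-chain ketone) are the only protecting groups.
2. Key disconnection: in ring A (the methoxy ring) the carbon carrying the diaryl-ether oxygen and the carbon carrying the lactone carbonyl are ortho to each other. This 1,2-pair maps onto the two carbons of an aryne, which is inserted between the 5-phenoxide of ring B and CO2 (the future C=O) in one three-component step.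
3. Ring B half: methyl orsellinate dibenzyl ether, lateral lithiation, acylation with (R)-δ-hexanolactone and thermodynamic spiroketalisation; then C5 bromination, borylation and oxidation to the 5-phenol.
4. Ring A half: 2,6-dibromo-4-methoxyphenol to the ortho-silylaryl triflate (retro-Brook, triflation); the remaining bromide is exchanged for the ketal-masked 2-oxoheptyl chain by Negishi coupling.
5. Ring order: tetrahydropyran and δ-lactone of the spiroketal together (step 5), then the seven-membered lactone (step 10); both benzene rings are bought.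

Key step: step 8

Remark: ring B is numbered as isochroman-1-one (C1 lactone carbonyl, C3 spiro carbon, O5, O6 and O8 on the benzene ring); (R)-δ-hexanolactone and 1-bromoheptan-2-one are taken as catalogue compounds.

**Route**

Step 1
Reactants: 1 2,6-dibromo-4-methoxyphenol
Product: 4 2-bromo-4-methoxy-6-(trimethylsilyl)phenyl trifluoromethanesulfonate, via silyl ether 2 (not isolated), via lithium phenoxide 3 (not isolated)
Conditions: HMDS, THF, 65 °C, evaporate; n-BuLi (1.05 equiv), THF, −78 °C; Tf2O, −78 °C to 0 °C
Reagents that add atoms: hexamethyldisilazane C[Si](C)(C)N[Si](C)(C)C; trifluoromethanesulfonic anhydride O=S(=O)(OS(=O)(=O)C(F)(F)F)C(F)(F)F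
Why: O-silylation, bromine–lithium exchange, 1,3-retro-Brook O-to-C silyl migration and triflation of the phenoxide is the standard one-pot route to ortho-silylaryl triflates, and one equivalent of n-BuLi should exchange only one of the two equivalent bromines because the phenoxide formed after silyl migration resists further exchange.

Step 2
Reactants: 5 1-bromoheptan-2-one
Product: 6 2-(bromomethyl)-2-pentyl-1,3-dioxolane
Conditions: ethylene glycol, p-TsOH (cat.), toluene, reflux, Dean–Stark
Reagents that add atoms: ethylene glycol OCCO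
Why: acid-catalysed ketalisation with azeotropic removal of water is routine for α-bromo ketones and masks the enolisable ketone for the organometallic and aryne steps.

Step 3
Reactants: 6 2-(bromomethyl)-2-pentyl-1,3-dioxolane; 4 2-bromo-4-methoxy-6-(trimethylsilyl)phenyl trifluoromethanesulfonate
Product: 8 4-methoxy-2-[(2-pentyl-1,3-dioxolan-2-yl)methyl]-6-(trimethylsilyl)phenyl trifluoromethanesulfonate, via organozinc bromide 7 (not isolated)
Conditions: Zn dust (TMSCl/BrCH2CH2Br-activated), LiCl, THF, 40 °C; then 4, Pd[P(t-Bu)3]2 (3 mol%), THF–NMP, 50 °C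
Reagents that add atoms: none
Why: Negishi sp2–sp3 coupling of a primary alkylzinc that has no β-hydrogen (the 2-pentyl homologue of the known (1,3-dioxolan-2-ylmethyl)zinc bromide), with zerovalent palladium bearing a bulky trialkylphosphine, which inserts into the C–Br bond in preference to the flanked C–OTf bond, under fluoride-free and base-free conditions that leave the silyl triflate intact.

Step 4
Reactants: 9 methyl orsellinate (methyl 2,4-dihydroxy-6-methylbenzoate)
Product: 10 methyl 2,4-bis(benzyloxy)-6-methylbenzoate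
Conditions: BnBr, K2CO3, DMF, 60 °C
Reagents that add atoms: benzyl bromide BrCc1ccccc1
Why: Williamson etherification of both phenols, the chelated 2-OH needing the warm DMF conditions, gives ethers that survive LDA, NBS, palladium and fluoride and leave by hydrogenolysis.

Step 5
Reactants: 10 methyl 2,4-bis(benzyloxy)-6-methylbenzoate; 11 (R)-6-methyloxan-2-one ((R)-δ-hexanolactone)
Product: 13 (3S,6'R)-6,8-bis(benzyloxy)-6'-methylspiro[isochromane-3,2'-oxan]-1-one, via hydroxy keto ester 12 (not isolated)
Conditions: 10 (2.1 equiv), LDA (2.2 equiv), THF, −78 °C; 11 (1 equiv); AcOH quench; then p-TsOH·H2O (cat.), toluene, 4 Å MS, rt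
Reagents that add atoms: none
Why: lateral lithiation of the ortho-toluate and Claisen-type C-acylation by the lactone, then acid-catalysed spiroketalisation with lactonisation; C6' comes unchanged from 11, and the spiro centre is set under thermodynamic control (lactone oxygen axial on the oxane chair by the anomeric effect, methyl equatorial), which corresponds to the (3S,6'R) isomer of the target.

Step 6
Reactants: 13 (3S,6'R)-6,8-bis(benzyloxy)-6'-methylspiro[isochromane-3,2'-oxan]-1-one
Product: 14 (3S,6'R)-6,8-bis(benzyloxy)-5-bromo-6'-methylspiro[isochromane-3,2'-oxan]-1-one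
Conditions: NBS, MeCN, 0 °C, dark
Reagents that add atoms: N-bromosuccinimide O=C1CCC(=O)N1Br
Why: electrophilic aromatic bromination should go to C5, which is para to the 8-benzyloxy and ortho to the 6-benzyloxy group, rather than to C7 between two benzyloxy groups, as in 3,5-dialkoxytoluenes.

Step 7
Reactants: 14 (3S,6'R)-6,8-bis(benzyloxy)-5-bromo-6'-methylspiro[isochromane-3,2'-oxan]-1-one
Product: 16 (3S,6'R)-6,8-bis(benzyloxy)-5-hydroxy-6'-methylspiro[isochromane-3,2'-oxan]-1-one, via pinacol boronate 15 (not isolated)
Conditions: B2pin2, Pd(OAc)2, SPhos, KOAc, 1,4-dioxane, 90 °C; then 30% H2O2, aq. NaHCO3, THF, 0 °C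
Reagents that add atoms: hydrogen peroxide OO
Why: Miyaura borylation with a biarylphosphine ligand suited to di-ortho-substituted bromides, then ipso-oxidation of the boronate by buffered peroxide, turns C–Br into C–OH without strong base, so the lactone and acyl ketal should survive.

Step 8
Reactants: 16 (3S,6'R)-6,8-bis(benzyloxy)-5-hydroxy-6'-methylspiro[isochromane-3,2'-oxan]-1-one; 8 4-methoxy-2-[(2-pentyl-1,3-dioxolan-2-yl)methyl]-6-(trimethylsilyl)phenyl trifluoromethanesulfonate
Product: 19 2-{[(3S,6'R)-6,8-bis(benzyloxy)-6'-methyl-1-oxospiro[isochromane-3,2'-oxan]-5-yl]oxy}-4-methoxy-6-[(2-pentyl-1,3-dioxolan-2-yl)methyl]benzoic acid, via potassium phenoxide 17 (not isolated), via aryne 18 (not isolated)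
Conditions: KH (1.05 equiv), THF, 0 °C; then CO2 (1 atm), KF, 18-crown-6, 8 (1.5 equiv), 0 °C to rt; aq. HCl to pH 3
Reagents that add atoms: carbon dioxide O=C=O
Why: Proposed new method: fluoride-induced desilylation and loss of triflate from 8 gives aryne 18, phenoxide 17 adds through oxygen to the aryne carbon remote from the side chain, and the ortho-aryloxyaryl anion, which meets no proton donor (KH leaves only H2, THF is the solvent), is carboxylated by CO2, so that the diaryl-ether C–O bond and the aryl–CO2 bond form in one operation. The closest known reaction types are the three-component coupling of arynes, amines and CO2 to anthranilic acids and the addition of phenoxides to arynes with acyl capture of the aryl anion (salicylate route to xanthones); the phenoxide/CO2 pairing on an aryne is the new element. The step closes no ring (the seven-membered ring follows in step 10) and creates no stereocentre; the two existing stereocentres are not involved. Three selectivities are needed: only O5 may react, which the benzyl ethers on O6 and O8 secure covalently; attack must occur at the aryne carbon meta to the side chain, which the neopentyl-like CH2–C(dioxolane) group next to the other aryne carbon and the bulk of the di-ortho-substituted phenoxide should enforce, the remote methoxy group adding little bias; and carboxylation must outrun protonation, which the absence of proton donors and the small size of CO2 should allow. Reversible O-carboxylation of 17 should only store the phenoxide, because the free phenoxide is by far the better nucleophile toward the aryne.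

Step 9
Reactants: 19 2-{[(3S,6'R)-6,8-bis(benzyloxy)-6'-methyl-1-oxospiro[isochromane-3,2'-oxan]-5-yl]oxy}-4-methoxy-6-[(2-pentyl-1,3-dioxolan-2-yl)methyl]benzoic acid
Product: 20 2-{[(3S,6'R)-6,8-dihydroxy-6'-methyl-1-oxospiro[isochromane-3,2'-oxan]-5-yl]oxy}-4-methoxy-6-[(2-pentyl-1,3-dioxolan-2-yl)methyl]benzoic acid
Conditions: H2 (1 atm), 10% Pd/C, EtOAc–MeOH, rt
Reagents that add atoms: none
Why: hydrogenolysis of the two aryl benzyl ethers leaves the dioxolane, diaryl ether, acid and acyl spiroketal untouched, since the molecule holds no other reducible group.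

Step 10
Reactants: 20 2-{[(3S,6'R)-6,8-dihydroxy-6'-methyl-1-oxospiro[isochromane-3,2'-oxan]-5-yl]oxy}-4-methoxy-6-[(2-pentyl-1,3-dioxolan-2-yl)methyl]benzoic acid
Product: 21 the depsidone dioxolane: the target skeleton with 8-OH free and the side-chain ketone as its 1,3-dioxolane, (S) at the spiro carbon and (R) at the methyl-bearing carbon
Conditions: EDC·HCl, DMAP, CH2Cl2 (0.003 M, slow addition), 0 °C to rt
Reagents that add atoms: none
Why: carbodiimide (Steglich-type) lactonisation, the usual depsidone ring closure, can only reach O6 (ortho to the ether oxygen, giving the seven-membered ring), while O8 is para to the ether oxygen and hydrogen-bonded to the lactone carbonyl, and high dilution suppresses intermolecular acylation.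

Step 11
Reactants: 21 the depsidone dioxolane
Product: 22 the target CNP0301127.1
Conditions: 1 M aq. HCl, THF, rt
Reagents that add atoms: water O
Why: mild acid hydrolysis of the dioxolane frees the 2-oxoheptyl ketone; the aryl lactone is slow to hydrolyse under these conditions, and any reversible opening of the acyl spiroketal should return to the same thermodynamic (anomeric) isomer, so the spiro configuration is retained.

**Compound list**
1 | 2,6-dibromo-4-methoxyphenol | COc1cc(Br)c(O)c(Br)c1 | starting material
2 | (2,6-dibromo-4-methoxyphenoxy)trimethylsilane | COc1cc(Br)c(O[Si](C)(C)C)c(Br)c1 | intermediate (not isolated)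
3 | lithium 2-bromo-4-methoxy-6-(trimethylsilyl)phenoxide | [Li+].[O-]c1c(Br)cc(OC)cc1[Si](C)(C)C | intermediate (not isolated)
4 | 2-bromo-4-methoxy-6-(trimethylsilyl)phenyl trifluoromethanesulfonate | COc1cc(Br)c(OS(=O)(=O)C(F)(F)F)c(c1)[Si](C)(C)C | intermediate
5 | 1-bromoheptan-2-one | CCCCCC(=O)CBr | starting material
6 | 2-(bromomethyl)-2-pentyl-1,3-dioxolane | CCCCCC1(CBr)OCCO1 | intermediate
7 | [(2-pentyl-1,3-dioxolan-2-yl)methyl]zinc bromide | CCCCCC1(C[Zn]Br)OCCO1 | intermediate (not isolated)
8 | 4-methoxy-2-[(2-pentyl-1,3-dioxolan-2-yl)methyl]-6-(trimethylsilyl)phenyl trifluoromethanesulfonate | CCCCCC1(Cc2cc(OC)cc(c2OS(=O)(=O)C(F)(F)F)[Si](C)(C)C)OCCO1 | intermediate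
9 | methyl orsellinate (methyl 2,4-dihydroxy-6-methylbenzoate) | COC(=O)c1c(C)cc(O)cc1O | starting material
10 | methyl 2,4-bis(benzyloxy)-6-methylbenzoate | COC(=O)c1c(C)cc(OCc2ccccc2)cc1OCc1ccccc1 | intermediate
11 | (R)-6-methyloxan-2-one ((R)-δ-hexanolactone) | C[C@@H]1CCCC(=O)O1 | starting material
12 | methyl 2,4-bis(benzyloxy)-6-[(6R)-6-hydroxy-2-oxoheptyl]benzoate | COC(=O)c1c(CC(=O)CCC[C@@H](C)O)cc(OCc2ccccc2)cc1OCc1ccccc1 | intermediate (not isolated)
13 | (3S,6'R)-6,8-bis(benzyloxy)-6'-methylspiro[isochromane-3,2'-oxan]-1-one | c1c(OCc2ccccc2)cc(OCc2ccccc2)c2c1C[C@]1(CCC[C@@H](C)O1)OC2=O | intermediate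
14 | (3S,6'R)-6,8-bis(benzyloxy)-5-bromo-6'-methylspiro[isochromane-3,2'-oxan]-1-one | Brc1c(OCc2ccccc2)cc(OCc2ccccc2)c2c1C[C@]1(CCC[C@@H](C)O1)OC2=O | intermediate
15 | (3S,6'R)-6,8-bis(benzyloxy)-6'-methyl-5-(4,4,5,5-tetramethyl-1,3,2-dioxaborolan-2-yl)spiro[isochromane-3,2'-oxan]-1-one | CC1(C)OB(OC1(C)C)c1c(OCc2ccccc2)cc(OCc2ccccc2)c2c1C[C@]1(CCC[C@@H](C)O1)OC2=O | intermediate (not isolated)
16 | (3S,6'R)-6,8-bis(benzyloxy)-5-hydroxy-6'-methylspiro[isochromane-3,2'-oxan]-1-one | Oc1c(OCc2ccccc2)cc(OCc2ccccc2)c2c1C[C@]1(CCC[C@@H](C)O1)OC2=O | intermediate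
17 | potassium 5-phenoxide of 16 | [K+].[O-]c1c(OCc2ccccc2)cc(OCc2ccccc2)c2c1C[C@]1(CCC[C@@H](C)O1)OC2=O | intermediate (not isolated)
18 | 3-methoxy-5-[(2-pentyl-1,3-dioxolan-2-yl)methyl]benzyne (1,2-didehydrobenzene) | CCCCCC1(CC2=CC(OC)=CC#C2)OCCO1 | intermediate (not isolated)
19 | 2-{[(3S,6'R)-6,8-bis(benzyloxy)-6'-methyl-1-oxospiro[isochromane-3,2'-oxan]-5-yl]oxy}-4-methoxy-6-[(2-pentyl-1,3-dioxolan-2-yl)methyl]benzoic acid | CCCCCC1(Cc2cc(OC)cc(Oc3c(OCc4ccccc4)cc(OCc4ccccc4)c4c3C[C@]3(CCC[C@@H](C)O3)OC4=O)c2C(=O)O)OCCO1 | intermediate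
20 | 2-{[(3S,6'R)-6,8-dihydroxy-6'-methyl-1-oxospiro[isochromane-3,2'-oxan]-5-yl]oxy}-4-methoxy-6-[(2-pentyl-1,3-dioxolan-2-yl)methyl]benzoic acid | CCCCCC1(Cc2cc(OC)cc(Oc3c(O)cc(O)c4c3C[C@]3(CCC[C@@H](C)O3)OC4=O)c2C(=O)O)OCCO1 | intermediate
21 | depsidone dioxolane (target with the side-chain ketone as 1,3-dioxolane; spiro carbon S, methyl carbon R) | CCCCCC1(OCCO1)Cc1cc(OC)cc2c1C(=O)Oc1cc(O)c3c(c1O2)C[C@]1(CCC[C@@H](C)O1)OC3=O | intermediate
22 | CNP0301127.1 (depsidone with 2-oxoheptyl and methoxy on ring A, 8-hydroxy spiro[isochromanone-oxane] ring B; spiro carbon S, methyl carbon R) | CCCCCC(=O)Cc1cc(OC)cc2c1C(=O)Oc1cc(O)c3c(c1O2)C[C@]1(CCC[C@@H](C)O1)OC3=O | target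

**Step count**
Total steps: 11. Longest linear sequence: 8 steps (steps 4 to 11, from methyl orsellinate 9).

**Steps most likely to fail**

Step 8 (proposed new method). What may go wrong: protonation of the aryl anion before it meets CO2; addition of the O-carboxylated phenoxide through its carbonate oxygen instead of the phenoxide oxygen; attack at the aryne carbon next to the side chain. Fallback with known copper chemistry and the regiochemistry fixed in an ortho-bromobenzoate, setting out from phenol 16 and dioxolane 6 and coming back at 20: 3,5-dibromoanisole (catalogue compound) is lithiated between the bromines (LDA, THF, −78 °C) and quenched with benzyl chloroformate to give benzyl 2,6-dibromo-4-methoxybenzoate F1. One bromine of F1 is exchanged by Negishi coupling with organozinc 7 (made from 6 as in step 3; Pd[P(t-Bu)3]2, THF, 50 °C) to give benzyl 2-bromo-4-methoxy-6-[(2-pentyl-1,3-dioxolan-2-yl)methyl]benzoate F2. Ullmann-type ether coupling of F2 with 16 (CuI, picolinic acid, K3PO4, DMSO, 80 °C) should give the diaryl ether benzyl ester F3. Hydrogenolysis under the conditions of step 9 removes the ester benzyl group together with the two ether benzyl groups and gives 20.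

Step 3. What may go wrong: slow zinc insertion into the neopentyl-type bromide; β-alkoxide elimination of the zinc reagent; competing oxidative addition at the triflate. Fallback by alkenylation and rearrangement, setting out from 4 and coming back at 8: Suzuki–Miyaura coupling of 4 with (E)-hept-1-enylboronic acid pinacol ester (Pd[P(t-Bu)3]2, K3PO4, toluene–H2O, 60 °C) gives (E)-2-(hept-1-enyl)-4-methoxy-6-(trimethylsilyl)phenyl trifluoromethanesulfonate F4. Epoxidation (mCPBA, NaHCO3, CH2Cl2) gives the racemic trans-epoxide F5. Meinwald rearrangement (BF3·OEt2, CH2Cl2, −40 °C; benzylic C–O ionisation, then 1,2-hydride shift) gives 4-methoxy-2-(2-oxoheptyl)-6-(trimethylsilyl)phenyl trifluoromethanesulfonate F6. Ketalisation (ethylene glycol, p-TsOH, toluene, Dean–Stark) gives 8.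

Step 5. What may go wrong: proton transfer from the ketone product to the benzylic anion; enolisation of the lactone; acid-induced dehydration of the lactol toward an isocoumarin before the ketal closes. Fallback with an open-chain Weinreb amide as acylating agent, setting out from 10 and 11 and coming back at 13: 11 is opened with MeNH(OMe)·HCl and AlMe3 (CH2Cl2, 0 °C) to (R)-5-hydroxy-N-methoxy-N-methylhexanamide F7, which is silylated (TBSCl, imidazole, DMF) to (R)-5-(tert-butyldimethylsilyloxy)-N-methoxy-N-methylhexanamide F8. Lithiated 10 (LDA, THF, −78 °C) adds to F8 through the stable chelated tetrahedral intermediate and gives, after work-up, methyl 2,4-bis(benzyloxy)-6-[(6R)-6-(tert-butyldimethylsilyloxy)-2-oxoheptyl]benzoate F9. p-TsOH·H2O in MeOH–CH2Cl2 removes the silyl group under conditions in which hemiketal formation, ketalisation and lactonisation follow directly, giving 13.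

**Further compounds**
F1 | step 8 | benzyl 2,6-dibromo-4-methoxybenzoate | COc1cc(Br)c(C(=O)OCc2ccccc2)c(Br)c1
F2 | step 8 | benzyl 2-bromo-4-methoxy-6-[(2-pentyl-1,3-dioxolan-2-yl)methyl]benzoate | CCCCCC1(Cc2cc(OC)cc(Br)c2C(=O)OCc2ccccc2)OCCO1
F3 | step 8 | benzyl 2-{[(3S,6'R)-6,8-bis(benzyloxy)-6'-methyl-1-oxospiro[isochromane-3,2'-oxan]-5-yl]oxy}-4-methoxy-6-[(2-pentyl-1,3-dioxolan-2-yl)methyl]benzoate | CCCCCC1(Cc2cc(OC)cc(Oc3c(OCc4ccccc4)cc(OCc4ccccc4)c4c3C[C@]3(CCC[C@@H](C)O3)OC4=O)c2C(=O)OCc2ccccc2)OCCO1
F4 | step 3 | (E)-2-(hept-1-enyl)-4-methoxy-6-(trimethylsilyl)phenyl trifluoromethanesulfonate | CCCCC/C=C/c1cc(OC)cc(c1OS(=O)(=O)C(F)(F)F)[Si](C)(C)C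
F5 | step 3 | 4-methoxy-2-(trans-3-pentyloxiran-2-yl)-6-(trimethylsilyl)phenyl trifluoromethanesulfonate (racemic, one enantiomer drawn) | CCCCC[C@H]1O[C@@H]1c1cc(OC)cc(c1OS(=O)(=O)C(F)(F)F)[Si](C)(C)C
F6 | step 3 | 4-methoxy-2-(2-oxoheptyl)-6-(trimethylsilyl)phenyl trifluoromethanesulfonate | CCCCCC(=O)Cc1cc(OC)cc(c1OS(=O)(=O)C(F)(F)F)[Si](C)(C)C
F7 | step 5 | (R)-5-hydroxy-N-methoxy-N-methylhexanamide | C[C@@H](O)CCCC(=O)N(C)OC
F8 | step 5 | (R)-5-(tert-butyldimethylsilyloxy)-N-methoxy-N-methylhexanamide | C[C@@H](O[Si](C)(C)C(C)(C)C)CCCC(=O)N(C)OC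
F9 | step 5 | methyl 2,4-bis(benzyloxy)-6-[(6R)-6-(tert-butyldimethylsilyloxy)-2-oxoheptyl]benzoate | COC(=O)c1c(CC(=O)CCC[C@@H](C)O[Si](C)(C)C(C)(C)C)cc(OCc2ccccc2)cc1OCc1ccccc1
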